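## The problem

The target is a furanoheliangolide-type germacranolide. Its ten-membered carbocycle (C1–C10) is spanned by a 3(2H)-furanone (C1 carbonyl, C2=C3, ring oxygen joining C3 and C10, methyl C14 on C10). It also carries a Z alkene C4=C5 (methyl C15), a trans-fused α-methylene-γ-lactone on C7/C8 (C11, C12 carbonyl, C13 methylene) and a (2S,3S)-2,3-epoxy-2-methylbutanoate on the C6 oxygen.

The medium ring holds two endocyclic alkenes and a one-atom oxygen bridge, so direct closure of the ten-membered ring is entropically and enthalpically poor. The ring is better unveiled from a smaller bicycle.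

Of the four ring stereocentres, C6 (S), C7 (R) and C8 (S) are contiguous, while the quaternary C10 (S) is 1,3 to C8 and too far from C7 for substrate control in an open chain. C10 therefore needs reagent control. Once set, its hydroxyl can relay to C8, because O8 is 1,3-anti to O10.

The oxygens on C6 and C8 are both γ to C12, so either can lactonise and the two must be told apart.

The α-methylene lactone and the furanone are Michael acceptors and the epoxy ester is fragile. Any C8 ketone with oxygen on C6 can eliminate or epimerise at C7. These groups must therefore appear late and without base.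

The enabling feature is that C3 (ketone oxidation level) and the oxygenated C8 face each other across the ring. A C3–C8 bond turns the ring into a decalin whose ring A (C3–C8 with C15 and C11–C13) is the skeleton of carvone. Eschenmoser–Tanabe fragmentation of the C2-keto C3/C8 epoxide cuts exactly this bond, leaving C8=O and a C2≡C3 alkyne that stores the oxidation level of C3.

## Retrosynthesis

**Ester.** The C6–O acyl bond is cut first: target 36 comes from alcohol 30 and epoxy acid 34 by Yamaguchi esterification. Carrying the ester earlier would leave a β-acyloxy ketone after the fragmentation, which eliminates far more readily than a silyl ether. Acid 34 goes back through epoxy alcohol 33 and (Z)-allylic alcohol 32 to angelic acid 31; the asymmetric epoxidation sets both ester stereocentres.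

**Lactone.** In 30 the O8–C12 bond is cut and C12 is returned to a methyl group, so silyl ether 29 comes from allylic alcohol 28 and this from the isopropenyl compound 27. Building the lactone by carbonylation instead would need a C7 ethynyl group that carvone cannot supply. The forward steps need an allylic oxidation that touches only the isopropenyl group and a lactonisation that can only use O8, hence the silyl ether on C6.

**Furanone and C8.** The O–C3 bond of 27 is cut to the α′-hydroxy ynone 26, which comes from triol 25 by oxidation of the propargylic alcohol. The C8 carbinol of 25 is traced to ketone 24, where the free C10 hydroxyl directs a 1,3-anti reduction. Diol 24 is the desilylated form of enynone 23.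

**Key disconnection.** The C3–C8 bond is re-formed: enynone 23 comes from ring-fusion epoxy ketone 20 and tosylhydrazide 21. Against a macrocyclisation this cut needs no ring closure, and the Z alkene is inherited from the cyclohexene. One step delivers both the C8 ketone and the C3 oxidation level. The forward reaction must fragment cold and without base so that C7 survives.

**Oxidation pattern of ring B.** Epoxy ketone 20 is simplified to epoxy ketone 18 (C1 oxygen by enolate hydroxylation), then to epoxy alcohol 17 and allylic alcohol 16. A hydroxyl-directed epoxidation of 16 is preferred to nucleophilic epoxidation of the corresponding enone, because base could eliminate the C10 oxygen and aromatise ring B.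

**Ring B.** The C2–C3 bond of 16 is cut to aldehyde 15 with a dienyl triflate at C3 (nickel/chromium-mediated closure). A reductive pinacol closure onto the enone carbonyl would expose the γ-silyloxy enone to the reductant and would need a later dehydration. A metathesis closure would have to compete with the isopropenyl group. Aldehyde 15 comes from the vinyl group of triflate 14 by anti-Markovnikov oxidation, and 14 from ketone 13.

**C6.** Silyl ether 13 comes from alcohol 12, its inverted ester 11 and the epimeric alcohol 10. γ-Oxygenation of the enone through the linear silyl dienol ether 9 can only come anti to the neighbouring isopropenyl group, so the inversion is placed here, on a simple monocycle. Dienol ether 9 is made from tertiary allylic alcohol 7.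

**C10 and the side chain.** The vinyl carbinol 7 comes from 2,3-epoxy alcohol 5 by reductive transposition, and 5 from allylic alcohol 4. Titanium-tartrate epoxidation is chosen because it acts only on the allylic alcohol alkene. An undirected dihydroxylation could not distinguish this alkene from the isopropenyl group. Alcohol 4 comes from acetate 3, the α′-alkylation product of (S)-carvone 1 with allylic chloride 2.

## Roads not taken

**Alternative 1:** The cut is the lactone bond C7–C11, with a temporary C6–C11 bond. A dirhodium carbenoid from the dienyl diazoacetate A1 would add to the E alkene C6=C7 and give the cyclopropane-fused lactone A2. Later opening of the vinylcyclopropane at C6 by an oxygen nucleophile with inversion would place the C6 oxygen and free C11 for methylenation.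
- Merits: the C6/C7/C8 triad is fixed by a rigid bicycle and stereospecific steps. This is better than the chosen plan, which needs a Mitsunobu inversion at C6 and a directed reduction at C8.
- Weak points: C8 and C10 of A1 each need their own asymmetric construction. The ten-membered ring must still be closed late by a macrocyclisation between C2 and C3. The cyclopropane opening must choose C6 over allylic transposition. The α-methylenation falls late on a crowded lactone.
- Against this the chosen plan sets the avoidance of any medium-ring closure and the supply of ten carbons and C7 from carvone.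

**Alternative 2:** The cut is C11–C12 and C12–O8. Palladium-catalysed cyclocarbonylation of the homopropargylic alcohol A3 with carbon monoxide would give A4, which is identical with compound 29 of the chosen route apart from its origin.
- Merits: the α-methylene lactone is made in one mild step. As an end-game this is better than the chosen two-step oxidation sequence with its chemoselective allylic oxidation.
- Weak points: it answers only the last ring. A3 already contains the bridged ten-membered system. Its C7 ethynyl group cannot come from carvone, so C7 would have to be set de novo and a terminal alkyne carried past the gold and fragmentation chemistry.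
- The chosen plan accepts two extra oxidation steps in exchange for the carvone isopropenyl group, which brings C11–C13 and the C7 configuration.

**Alternative 3:** The cut forms O–C10 and C9–C10 and breaks O–C7. A copper carbenoid from the dihydropyranyl diazoketone A5 would be trapped by the ring oxygen, and the oxonium ylide would shift [2,3] to the oxa-bridged ketone A6.
- Merits: one step builds the oxygen bridge, the ten-membered carbocycle and the quaternary C10. This is more ring-forming power than the chosen key step, which creates no stereocentre and needs a separate furanone closure.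
- Weak points: the C10 configuration rests on the ylide geometry. [1,2]-Shift and C–H insertion compete. A6 lacks C11–C13 and has a saturated C2–C3. A three-carbon unit would have to be attached at C7 with stereocontrol through a medium-ring silyl enol ether, C8 set and the furanone dehydrogenated.
- The chosen plan has a longer preparation of its fragmentation substrate, but all carbons and C7 are in place before the ring is opened.

Key step: step 16

Remark on the chemistry: centres that are later erased or re-oxidised (C1, C2, C3, and C8 before step 18) are expected as epimer mixtures and are drawn without configuration; all such mixtures converge.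

## Route

Step 1
Reactants: 1 (S)-carvone; 2 (E)-4-chloro-3-methylbut-2-enyl acetate
Product: 3 (E)-3-methyl-4-[(1R,6S)-3-methyl-2-oxo-6-(prop-1-en-2-yl)cyclohex-3-en-1-yl]but-2-enyl acetate
Conditions: LDA, THF, −78 °C; then 2, NaI (cat.), DMPU, −78 → −20 °C
Reagents that add atoms: none
Why: Kinetic deprotonation of carvone occurs at the α′ methylene (C8), and the cross-conjugated lithium enolate is C-alkylated by the allylic halide (iodide formed in situ by Finkelstein exchange) anti to the C7 isopropenyl group. The new C8 centre is erased in step 10.

Step 2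
Reactants: 3 acetate
Product: 4 (5S,6R)-6-[(E)-4-hydroxy-2-methylbut-2-enyl]-2-methyl-5-(prop-1-en-2-yl)cyclohex-2-enone
Conditions: K2CO3 (cat.), MeOH, 0 °C
Reagents that add atoms: none
Why: Mild transesterification frees the primary allylic alcohol that will direct the epoxidation; the enone is stable under these conditions.

Step 3
Reactants: 4 allylic alcohol
Product: 5 (5S,6R)-6-{[(2S,3S)-3-(hydroxymethyl)-2-methyloxiran-2-yl]methyl}-2-methyl-5-(prop-1-en-2-yl)cyclohex-2-enone
Conditions: Ti(OiPr)4, L-(+)-diethyl tartrate, t-BuOOH, 4 Å MS, CH2Cl2, −20 °C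
Reagents that add atoms: tert-butyl hydroperoxide CC(C)(C)OO
Why: Sharpless asymmetric epoxidation acts only on the alkene bound to titanium through the allylic hydroxyl, so the isopropenyl and enone alkenes stay. For this (E)-3-methyl-2-alkenol the L-(+)-tartrate delivers oxygen to the face that makes C10 S (reagent control).

Step 4
Reactants: 5 epoxy alcohol
Product: 7 (5S,6R)-6-[(2S)-2-hydroxy-2-methylbut-3-enyl]-2-methyl-5-(prop-1-en-2-yl)cyclohex-2-enone, via epoxy iodide 6 (not isolated)
Conditions: I2, PPh3, imidazole, THF, 0 °C; then Zn, AcOH, 0 °C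
Reagents that add atoms: none
Why: Appel-type iodination of the primary alcohol and zinc-induced reductive opening of the 2,3-epoxy iodide transpose the oxygen to a tertiary vinyl carbinol. The C10–O bond is never broken, so C10 stays S.

Step 5
Reactants: 7 tertiary allylic alcohol
Product: 9 linear bis-silyl dienol ether (C3 triethylsilyl enol ether with C3=C4 and C5=C6; C10 triethylsilyl ether), via tertiary triethylsilyl ether 8 (not isolated)
Conditions: Et3SiOTf, 2,6-lutidine, CH2Cl2, −78 °C; then Et3N, Et3SiOTf, 0 °C
Reagents that add atoms: triethylsilyl trifluoromethanesulfonate CC[Si](CC)(CC)OS(=O)(=O)C(F)(F)F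
Why: The tertiary alcohol is silylated first. Soft enolisation then removes a proton from the unhindered γ methylene C6 rather than the tertiary α′ C8–H, giving the extended silyl dienol ether.

Step 6
Reactants: 9 bis-silyl dienol ether
Product: 10 γ-hydroxy enone with the C6 hydroxyl trans to the C7 isopropenyl group (C6 R; C10 triethylsilyl ether)
Conditions: dimethyldioxirane, acetone/CH2Cl2, −78 °C; aqueous NaHCO3 work-up
Reagents that add atoms: dimethyldioxirane CC1(C)OO1
Why: Vinylogous Rubottom oxidation: the dioxirane attacks the terminal C5=C6 bond of the 1-silyloxy diene, which is far more nucleophilic than the vinyl and isopropenyl groups. Attack comes from the face opposite the adjacent C7 substituent, and collapse gives the γ-hydroxy enone.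

Step 7
Reactants: 10 trans γ-hydroxy enone
Product: 11 C6 4-nitrobenzoate with inverted C6 (C6 S, oxygen cis to the isopropenyl group)
Conditions: 4-nitrobenzoic acid, PPh3, diisopropyl azodicarboxylate, toluene, 0 °C → rt
Reagents that add atoms: 4-nitrobenzoic acid OC(=O)c1ccc(cc1)[N+](=O)[O-]
Why: Mitsunobu reaction: SN2 displacement of the alkoxyphosphonium by the acidic carboxylate inverts C6 to the configuration of the target.

Step 8
Reactants: 11 4-nitrobenzoate
Product: 12 γ-hydroxy enone with the C6 hydroxyl cis to the isopropenyl group (C6 S)
Conditions: K2CO3, MeOH, 0 °C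
Reagents that add atoms: none
Why: Methanolysis of the activated aryl ester; the tertiary triethylsilyl ether is stable to these conditions.

Step 9
Reactants: 12 cis γ-hydroxy enone
Product: 13 C6 tert-butyldimethylsilyl ether (C10 triethylsilyl ether, C3 ketone)
Conditions: t-BuMe2SiOTf, 2,6-lutidine, CH2Cl2, −78 → 0 °C
Reagents that add atoms: tert-butyldimethylsilyl trifluoromethanesulfonate CC(C)(C)[Si](C)(C)OS(=O)(=O)C(F)(F)F
Why: Silylation of the hindered secondary alcohol with the silyl triflate. This ether must outlast the triethylsilyl ethers and keep O6 out of the later lactonisation.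

Step 10
Reactants: 13 silyl-protected ketone
Product: 14 cross-conjugated dienyl triflate (triflate on C3, C3=C8 and C4=C5)
Conditions: KHMDS, THF, −78 °C; then PhNTf2
Reagents that add atoms: N-phenyl-bis(trifluoromethanesulfonimide) FC(F)(F)S(=O)(=O)N(c1ccccc1)S(=O)(=O)C(F)(F)F
Why: Kinetic deprotonation of the α′ methine C8–H and O-sulfonylation of the enolate. This turns the carvone carbonyl carbon C3 into a latent nucleophile and erases the C8 centre.

Step 11
Reactants: 14 dienyl triflate
Product: 15 aldehyde (side chain CH2–C(CH3)(OSiEt3)–CH2–CHO; the aldehyde carbon is C2)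
Conditions: PdCl2(PhCN)2 (cat.), CuCl2·2H2O (cat.), AgNO2 (cat.), O2 (1 atm), t-BuOH/MeNO2, rt
Reagents that add atoms: dioxygen O=O
Why: Aldehyde-selective Wacker-type oxidation: divalent palladium engages only the monosubstituted vinyl group. The adjacent fully substituted silyloxy carbon steers the oxygen to the terminal carbon.

Step 12
Reactants: 15 aldehyde
Product: 16 bicyclic allylic alcohol (ring B closed; C2 hydroxyl, C3=C8, C4=C5)
Conditions: CrCl2, NiCl2 (cat.), DMF, rt
Reagents that add atoms: none
Why: Intramolecular Nozaki–Hiyama–Kishi reaction: nickel inserts into the dienyl triflate, the dienyl group passes to chromium and adds 1,2 to the aldehyde. This closes the six-membered ring B at C2–C3 under neutral conditions; the C2 configuration is immaterial.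

Step 13
Reactants: 16 allylic alcohol
Product: 17 ring-fusion epoxy alcohol (C3–C8 epoxide syn to the C2 hydroxyl)
Conditions: VO(acac)2 (cat.), t-BuOOH, CH2Cl2, 0 °C
Reagents that add atoms: tert-butyl hydroperoxide CC(C)(C)OO
Why: Vanadium-catalysed hydroxyl-directed epoxidation delivers oxygen to the allylic tetrasubstituted C3=C8 bond only. No base is present, so ring B cannot aromatise by loss of the C10 oxygen.

Step 14
Reactants: 17 epoxy alcohol
Product: 18 ring-fusion α,β-epoxy ketone (C2 ketone, C1 methylene)
Conditions: Dess–Martin periodinane, NaHCO3, CH2Cl2, 0 °C → rt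
Reagents that add atoms: none
Why: Buffered Dess–Martin oxidation of the secondary alcohol leaves the acid-sensitive vinyl epoxide and the silyl ethers untouched.

Step 15
Reactants: 18 epoxy ketone
Product: 20 fragmentation precursor (ring-fusion α,β-epoxy ketone with C1 and C10 triethylsilyl ethers and C6 tert-butyldimethylsilyl ether), via hydroxy epoxy ketone 19 (not isolated)
Conditions: LiHMDS, THF, −78 °C; 2-(phenylsulfonyl)-3-phenyloxaziridine; then Et3SiCl, −78 → 0 °C
Reagents that add atoms: 2-(phenylsulfonyl)-3-phenyloxaziridine O1C(c2ccccc2)N1S(=O)(=O)c1ccccc1; chlorotriethylsilane CC[Si](Cl)(CC)CC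
Why: The ketone can enolise only toward C1. Davis hydroxylation of the lithium enolate and silylation of the alkoxide install the C1 oxygen; the low temperature suppresses β-elimination of the C10 silyloxy group, and both C1 epimers serve.

Step 16
Reactants: 20 ring-fusion epoxy ketone; 21 p-toluenesulfonyl hydrazide
Product: 23 ten-membered enynone (C8 ketone, C2≡C3, Z C4=C5; C1 and C10 triethylsilyl ethers, C6 tert-butyldimethylsilyl ether), via epoxy tosylhydrazone 22 (not isolated)
Conditions: AcOH/CH2Cl2 (1:1), −20 → 0 °C
Reagents that add atoms: none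
Why: Eschenmoser–Tanabe fragmentation: acid-catalysed condensation at the only ketone (C2) gives hydrazone 22, whose N–H ionisation opens the C3–O bond of the epoxide to a tosylazo-alkene with the oxygen left on C8. The C8 oxygen then forms the carbonyl while the C3–C8 bond breaks, C2≡C3 forms and dinitrogen and toluenesulfinate leave (a Grob-type fragmentation). The closest known reaction is the conversion of the ring-fusion epoxide of bicyclo[4.4.0]dec-1(6)-en-2-one into cyclodec-5-ynone. No ring is closed: the bond shared by rings A and B is cut, so the ten-membered ring is unveiled and the Z geometry of C4=C5 is inherited from the cyclohexene. No stereocentre is formed; C2, C3 and the old C8 lose their configuration, so the epimer mixtures converge, while C6, C7 and C10 are untouched. Regiochemistry is fixed because the epoxide is the only good α-leaving group of the hydrazone and C1 carries a silyl ether; the azo-diene cannot electrocyclise because C2 and C5 are held s-trans about C3–C4. The selectivity that matters is preservation of C7 (α to the new ketone and allylic) and of the β-silyloxy group at C6; cold acetic acid without base is expected to secure both.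

Step 17
Reactants: 23 enynone
Product: 24 enynone diol (free C1 and C10 hydroxyls, C6 silyl ether, C8 ketone)
Conditions: HF·pyridine, pyridine, THF, 0 °C
Reagents that add atoms: none
Why: Buffered fluoride cleaves the two triethylsilyl ethers much faster than the hindered secondary tert-butyldimethylsilyl ether. The weakly acidic medium does not enolise the β-silyloxy ketone.

Step 18
Reactants: 24 enynone diol
Product: 25 enyne triol (C8 S alcohol; C1, C8 and C10 hydroxyls)
Conditions: Me4NBH(OAc)3, AcOH/MeCN (1:1), −30 °C
Reagents that add atoms: none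
Why: Evans–Saksena reduction: the C10 hydroxyl exchanges onto boron and delivers hydride intramolecularly through a chair transition state. This gives the 1,3-anti relation between O10 and the new O8 (C8 S); the silylated C6 oxygen cannot direct.

Step 19
Reactants: 25 triol
Product: 27 furanone (3(2H)-furanone bridging C3 and C10; free C8 hydroxyl, C6 silyl ether, C7 isopropenyl), via hydroxy ynone 26 (not isolated)
Conditions: MnO2, CH2Cl2, rt; filter; then Ph3PAuCl (cat.), AgOTf (cat.), toluene, rt
Reagents that add atoms: none
Why: Activated MnO2 oxidises only the propargylic secondary alcohol, which also erases the C1 epimers. Monovalent gold then activates the ynone for 5-endo-dig addition of the C10 hydroxyl to C3, a known furanone synthesis that also relieves the alkyne strain.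

Step 20
Reactants: 27 furanone
Product: 28 allylic alcohol (C12 hydroxymethyl on the C11=C13 alkene)
Conditions: SeO2 (cat.), t-BuOOH, CH2Cl2, rt
Reagents that add atoms: tert-butyl hydroperoxide CC(C)(C)OO
Why: Selenium dioxide allylic oxidation (ene reaction, then [2,3]-shift) of the isopropenyl methyl group. The C4=C5 alkene is deactivated by conjugation with the furanone; any enal formed converges in the next step.

Step 21
Reactants: 28 allylic alcohol
Product: 29 α-methylene-γ-lactone, C6 tert-butyldimethylsilyl ether
Conditions: TEMPO (cat.), PhI(OAc)2, CH2Cl2, rt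
Reagents that add atoms: none
Why: Oxidative lactonisation: the primary allylic alcohol is oxidised to the enal, trapped by the C8 hydroxyl as a lactol and oxidised again. Because O6 is silylated only the trans-fused 8,12-lactone can form.

Step 22
Reactants: 29 silyl ether
Product: 30 C6 alcohol (the target without its acyl group)
Conditions: HF·pyridine, THF, 0 °C → rt
Reagents that add atoms: none
Why: Acidic fluoride removes the silyl ether without generating a C6 alkoxide, so neither translactonisation nor conjugate addition to the methylene lactone is expected.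

Step 23
Reactants: 31 angelic acid, (Z)-2-methylbut-2-enoic acid
Product: 32 (Z)-2-methylbut-2-en-1-ol
Conditions: LiAlH4, Et2O, 0 °C
Reagents that add atoms: none
Why: Hydride reduction of the acid to the allylic alcohol; the Z geometry is retained.

Step 24
Reactants: 32 (Z)-allylic alcohol
Product: 33 [(2R,3S)-2,3-dimethyloxiran-2-yl]methanol
Conditions: Ti(OiPr)4, D-(−)-diethyl tartrate, t-BuOOH, 4 Å MS, CH2Cl2, −20 °C
Reagents that add atoms: tert-butyl hydroperoxide CC(C)(C)OO
Why: Sharpless asymmetric epoxidation; the D-(−)-tartrate selects the face that gives the (2R,3S) epoxy alcohol, and the cis relation of CH2OH and the C3 methyl follows from the Z alkene.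

Step 25
Reactants: 33 epoxy alcohol
Product: 34 (2S,3S)-2,3-dimethyloxirane-2-carboxylic acid
Conditions: TEMPO (cat.), PhI(OAc)2, MeCN/H2O (1:1), rt
Reagents that add atoms: water O
Why: Oxoammonium oxidation of the primary alcohol through the aldehyde hydrate to the acid leaves the epoxide intact. The C2 descriptor changes from R to S only because the priorities change.

Step 26
Reactants: 30 C6 alcohol; 34 epoxy acid
Product: 36 CNP0258430.1, via mixed anhydride 35 (not isolated)
Conditions: 34, 2,4,6-trichlorobenzoyl chloride, Et3N, THF, rt; then 30, DMAP, toluene, rt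
Reagents that add atoms: none
Why: Yamaguchi esterification: DMAP opens the mixed anhydride at the epoxy acid carbonyl and the acylpyridinium acylates the hindered C6 hydroxyl. All stereocentres are retained.

## Compound list

1 | (S)-carvone | CC1=CC[C@@H](CC1=O)C(C)=C | starting material
2 | (E)-4-chloro-3-methylbut-2-enyl acetate | CC(=O)OC/C=C(\C)CCl | starting material
3 | (E)-3-methyl-4-[(1R,6S)-3-methyl-2-oxo-6-(prop-1-en-2-yl)cyclohex-3-en-1-yl]but-2-enyl acetate | C=C(C)[C@H]1CC=C(C)C(=O)[C@@H]1C/C(C)=C/COC(C)=O | intermediate
4 | (5S,6R)-6-[(E)-4-hydroxy-2-methylbut-2-enyl]-2-methyl-5-(prop-1-en-2-yl)cyclohex-2-enone | C=C(C)[C@H]1CC=C(C)C(=O)[C@@H]1C/C(C)=C/CO | intermediate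
5 | (5S,6R)-6-{[(2S,3S)-3-(hydroxymethyl)-2-methyloxiran-2-yl]methyl}-2-methyl-5-(prop-1-en-2-yl)cyclohex-2-enone | C=C(C)[C@H]1CC=C(C)C(=O)[C@@H]1C[C@]2(C)O[C@H]2CO | intermediate
6 | epoxy iodide (5 with iodine in place of the primary hydroxyl, same configuration) | C=C(C)[C@H]1CC=C(C)C(=O)[C@@H]1C[C@]2(C)O[C@H]2CI | intermediate
7 | (5S,6R)-6-[(2S)-2-hydroxy-2-methylbut-3-enyl]-2-methyl-5-(prop-1-en-2-yl)cyclohex-2-enone | C=C(C)[C@H]1CC=C(C)C(=O)[C@@H]1C[C@](C)(O)C=C | intermediate
8 | triethylsilyl ether of 7 at the tertiary (C10) oxygen | C=C(C)[C@H]1CC=C(C)C(=O)[C@@H]1C[C@](C)(O[Si](CC)(CC)CC)C=C | intermediate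
9 | linear bis-silyl dienol ether (C3 OSiEt3, C3=C4, C5=C6; C10 OSiEt3; C8 side chain trans to isopropenyl) | C=C(C)[C@H]1C=CC(C)=C(O[Si](CC)(CC)CC)[C@@H]1C[C@](C)(O[Si](CC)(CC)CC)C=C | intermediate
10 | γ-hydroxy enone, C6 hydroxyl trans to the C7 isopropenyl group (C6 R, C10 S) | C=C(C)[C@H]1[C@H](O)C=C(C)C(=O)[C@@H]1C[C@](C)(O[Si](CC)(CC)CC)C=C | intermediate
11 | C6 4-nitrobenzoate, C6 inverted (C6 S, oxygen cis to isopropenyl) | C=C(C)[C@H]1[C@@H](OC(=O)c2ccc(cc2)[N+](=O)[O-])C=C(C)C(=O)[C@@H]1C[C@](C)(O[Si](CC)(CC)CC)C=C | intermediate
12 | γ-hydroxy enone, C6 hydroxyl cis to isopropenyl (C6 S) | C=C(C)[C@H]1[C@@H](O)C=C(C)C(=O)[C@@H]1C[C@](C)(O[Si](CC)(CC)CC)C=C | intermediate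
13 | C6 tert-butyldimethylsilyl ether of 12 | C=C(C)[C@H]1[C@@H](O[Si](C)(C)C(C)(C)C)C=C(C)C(=O)[C@@H]1C[C@](C)(O[Si](CC)(CC)CC)C=C | intermediate
14 | dienyl triflate (C3 triflate, C3=C8, C4=C5; vinyl carbinol silyl ether side chain) | C=C(C)[C@H]1[C@@H](O[Si](C)(C)C(C)(C)C)C=C(C)C(OS(=O)(=O)C(F)(F)F)=C1C[C@](C)(O[Si](CC)(CC)CC)C=C | intermediate
15 | dienyl triflate aldehyde (C2 aldehyde, C10 S) | C=C(C)[C@H]1[C@@H](O[Si](C)(C)C(C)(C)C)C=C(C)C(OS(=O)(=O)C(F)(F)F)=C1C[C@](C)(O[Si](CC)(CC)CC)CC=O | intermediate
16 | bicyclic allylic alcohol (ring B closed, C2 hydroxyl as epimers, C3=C8, C4=C5) | C=C(C)[C@H]1[C@@H](O[Si](C)(C)C(C)(C)C)C=C(C)C2=C1C[C@](C)(O[Si](CC)(CC)CC)CC2O | intermediate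
17 | ring-fusion epoxy alcohol (C3–C8 epoxide syn to the C2 hydroxyl) | C=C(C)[C@H]1[C@@H](O[Si](C)(C)C(C)(C)C)C=C(C)C23OC21C[C@](C)(O[Si](CC)(CC)CC)CC3O | intermediate
18 | ring-fusion epoxy ketone (C2 ketone, C1 methylene) | C=C(C)[C@H]1[C@@H](O[Si](C)(C)C(C)(C)C)C=C(C)C23OC21C[C@](C)(O[Si](CC)(CC)CC)CC3=O | intermediate
19 | hydroxy epoxy ketone (C1 hydroxyl, epimers) | C=C(C)[C@H]1[C@@H](O[Si](C)(C)C(C)(C)C)C=C(C)C23OC21C[C@](C)(O[Si](CC)(CC)CC)C(O)C3=O | intermediate
20 | fragmentation precursor: ring-fusion α,β-epoxy ketone, C1 and C10 OSiEt3, C6 OSiMe2tBu (C6 S, C10 S, C7 as in carvone) | C=C(C)[C@H]1[C@@H](O[Si](C)(C)C(C)(C)C)C=C(C)C23OC21C[C@](C)(O[Si](CC)(CC)CC)C(O[Si](CC)(CC)CC)C3=O | intermediate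
21 | p-toluenesulfonyl hydrazide | Cc1ccc(cc1)S(=O)(=O)NN | starting material
22 | epoxy tosylhydrazone of 20 at C2 | C=C(C)[C@H]1[C@@H](O[Si](C)(C)C(C)(C)C)C=C(C)C23OC21C[C@](C)(O[Si](CC)(CC)CC)C(O[Si](CC)(CC)CC)C3=NNS(=O)(=O)c1ccc(C)cc1 | intermediate
23 | ten-membered enynone (C8 ketone, C2≡C3, Z C4=C5; C1 and C10 OSiEt3, C6 OSiMe2tBu) | C=C(C)[C@H]1[C@@H](O[Si](C)(C)C(C)(C)C)/C=C(C)\C#CC(O[Si](CC)(CC)CC)[C@@](C)(O[Si](CC)(CC)CC)CC1=O | intermediate
24 | enynone diol (C1 and C10 hydroxyls free) | C=C(C)[C@H]1[C@@H](O[Si](C)(C)C(C)(C)C)/C=C(C)\C#CC(O)[C@@](C)(O)CC1=O | intermediate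
25 | enyne triol (C8 S alcohol) | C=C(C)[C@H]1[C@@H](O[Si](C)(C)C(C)(C)C)/C=C(C)\C#CC(O)[C@@](C)(O)C[C@@H]1O | intermediate
26 | α′-hydroxy ynone (C1 ketone) | C=C(C)[C@H]1[C@@H](O[Si](C)(C)C(C)(C)C)/C=C(C)\C#CC(=O)[C@@](C)(O)C[C@@H]1O | intermediate
27 | furanone with free C8 hydroxyl, C6 silyl ether and C7 isopropenyl | C=C(C)[C@H]1[C@@H](O[Si](C)(C)C(C)(C)C)/C=C(C)\C2=CC(=O)[C@@](C)(O2)C[C@@H]1O | intermediate
28 | allylic alcohol (C12 hydroxyl) | C=C(CO)[C@H]1[C@@H](O[Si](C)(C)C(C)(C)C)/C=C(C)\C2=CC(=O)[C@@](C)(O2)C[C@@H]1O | intermediate
29 | α-methylene lactone, C6 tert-butyldimethylsilyl ether | C=C1C(=O)O[C@H]2C[C@]3(C)OC(=CC3=O)/C(C)=C\[C@H](O[Si](C)(C)C(C)(C)C)[C@H]12 | intermediate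
30 | C6 alcohol (target without the acyl group) | C=C1C(=O)O[C@H]2C[C@]3(C)OC(=CC3=O)/C(C)=C\[C@H](O)[C@H]12 | intermediate
31 | angelic acid, (Z)-2-methylbut-2-enoic acid | C/C=C(/C)C(O)=O | starting material
32 | (Z)-2-methylbut-2-en-1-ol | C/C=C(/C)CO | intermediate
33 | [(2R,3S)-2,3-dimethyloxiran-2-yl]methanol | OC[C@@]1(C)O[C@H]1C | intermediate
34 | (2S,3S)-2,3-dimethyloxirane-2-carboxylic acid | OC(=O)[C@@]1(C)O[C@H]1C | intermediate
35 | mixed anhydride of 34 with 2,4,6-trichlorobenzoic acid | O=C(OC(=O)[C@@]1(C)O[C@H]1C)c1c(Cl)cc(Cl)cc1Cl | intermediate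
36 | CNP0258430.1 | C=C1C(=O)O[C@H]2C[C@]3(C)OC(=CC3=O)/C(C)=C\[C@H](OC(=O)[C@@]3(C)O[C@H]3C)[C@H]12 | target

## Step count and least certain steps

Total step count: 26. Longest linear sequence: 23 (steps 1–22 and 26); the acid branch (steps 23–25) joins in step 26.

**Step 16 (key step).**
- What may go wrong: hydrazone formation at the hindered, doubly α-oxygenated ketone may be slow, leaving time for acid-mediated opening of the allylic epoxide or loss of the silyl ethers. After fragmentation, enolisation of the new ketone toward C7 could cause epimerisation or β-elimination of the C6 silyloxy group.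
- Fallback: from 20, condensation with 1-amino-2-phenylaziridine would give the N-aziridinyl imine F1. Heating F1 in toluene without acid or base would fragment it with loss of styrene and dinitrogen, returning to the route at 23.

**Step 11.**
- What may go wrong: regiochemical leakage to Markovnikov oxidation (methyl ketone), or diversion of palladium by the electron-rich dienyl triflate.
- Fallback: ring B is closed by metathesis instead. From 14, Stille coupling with tributyl(1-ethoxyvinyl)stannane (Pd(PPh3)4, LiCl, CuI) would give the 2-ethoxy diene F2. Ring-closing metathesis with the second-generation Grubbs catalyst would give the cyclic dienol ether F3. Dimethyldioxirane followed by aqueous work-up would give the α′-hydroxy dienone F4, and chlorotriethylsilane/imidazole its silyl ether F5. Nucleophilic epoxidation (t-BuOOH, DBU) would then rejoin the route at 20. This path has its own weakness: the isopropenyl group can compete in the metathesis, and the epoxidation needs base.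

**Step 6 (with step 5).**
- What may go wrong: formation of the cross-conjugated dienol ether in step 5, attack of the oxidant at the enol ether carbon C4 instead of C6, or poor facial selectivity.
- Fallback: from 9, singlet oxygen (O2, light, tetraphenylporphyrin, CH2Cl2, −78 °C) would add across C3 and C6 in a [4+2] sense, anti to the isopropenyl group, to give the endoperoxide F6. Reduction with triphenylphosphine and aqueous work-up would return to the route at 10.

**Step 18.**
- What may go wrong: poor facial selectivity if the medium ring cannot adopt the chair delivery with the ring carbon C1 equatorial, or slow exchange of the tertiary hydroxyl on boron.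
- Fallback: reagent control. From 23 (both triethylsilyl ethers still in place), reduction with catecholborane and the (R)-configured B-methyl Corey–Bakshi–Shibata oxazaborolidine would give the silyl-protected C8 S alcohol F7; here C7 is the large and C9 the small substituent. HF·pyridine would then return to the route at 25.

**Step 20.**
- What may go wrong: loss of chemoselectivity (oxidation at C15 or at C6–H) or over-oxidation.
- Fallback: from 27, a Schenck ene reaction with singlet oxygen at the isopropenyl group would give the allylic hydroperoxide F8. Reduction with triphenylphosphine would return to the route at 28.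

## Further compounds

F1 | step 16 | N-aziridinyl imine of 20 with 1-amino-2-phenylaziridine (racemic reagent) | C=C(C)[C@H]1[C@@H](O[Si](C)(C)C(C)(C)C)C=C(C)C23OC21C[C@](C)(O[Si](CC)(CC)CC)C(O[Si](CC)(CC)CC)C3=NN1CC1c1ccccc1
F2 | step 11 | 2-ethoxy diene from Stille coupling of 14 | C=C(C)[C@H]1[C@@H](O[Si](C)(C)C(C)(C)C)C=C(C)C(C(=C)OCC)=C1C[C@](C)(O[Si](CC)(CC)CC)C=C
F3 | step 11 | cyclic dienol ether (ring B closed by metathesis) | C=C(C)[C@H]1[C@@H](O[Si](C)(C)C(C)(C)C)C=C(C)C2=C1C[C@](C)(O[Si](CC)(CC)CC)C=C2OCC
F4 | step 11 | α′-hydroxy ring-fusion dienone (C1 hydroxyl, epimers) | C=C(C)[C@H]1[C@@H](O[Si](C)(C)C(C)(C)C)C=C(C)C2=C1C[C@](C)(O[Si](CC)(CC)CC)C(O)C2=O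
F5 | step 11 | C1 triethylsilyl ether of F4 | C=C(C)[C@H]1[C@@H](O[Si](C)(C)C(C)(C)C)C=C(C)C2=C1C[C@](C)(O[Si](CC)(CC)CC)C(O[Si](CC)(CC)CC)C2=O
F6 | step 6 | 3,6-endoperoxide of dienol ether 9 (peroxide bridge anti to isopropenyl) | C=C(C)[C@H]1[C@H]2C=C(C)[C@](O[Si](CC)(CC)CC)(OO2)[C@@H]1C[C@](C)(O[Si](CC)(CC)CC)C=C
F7 | step 18 | C8 S alcohol with C1 and C10 triethylsilyl ethers | C=C(C)[C@H]1[C@@H](O[Si](C)(C)C(C)(C)C)/C=C(C)\C#CC(O[Si](CC)(CC)CC)[C@@](C)(O[Si](CC)(CC)CC)C[C@@H]1O
F8 | step 20 | allylic hydroperoxide at C12 | C=C(COO)[C@H]1[C@@H](O[Si](C)(C)C(C)(C)C)/C=C(C)\C2=CC(=O)[C@@](C)(O2)C[C@@H]1O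
A1 | alternative 1 | dienyl diazoacetate | [N-]=[N+]=CC(=O)O[C@@H](C[C@](C)(O[Si](CC)(CC)CC)C#C[Si](C)(C)C)/C=C/C=C(C)\CO[Si](C)(C)C(C)(C)C
A2 | alternative 1 | vinylcyclopropane-fused γ-lactone | O=C1O[C@@H](C[C@](C)(O[Si](CC)(CC)CC)C#C[Si](C)(C)C)[C@@H]2[C@@H](/C=C(C)\CO[Si](C)(C)C(C)(C)C)[C@H]12
A3 | alternative 2 | furanone-bridged C7 ethynyl C8 alcohol | C#C[C@H]1[C@@H](O[Si](C)(C)C(C)(C)C)/C=C(C)\C2=CC(=O)[C@@](C)(O2)C[C@@H]1O
A4 | alternative 2 | C6 silyl ether of the target core (same structure as 29) | C=C1C(=O)O[C@H]2C[C@]3(C)OC(=CC3=O)/C(C)=C\[C@H](O[Si](C)(C)C(C)(C)C)[C@H]12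
A5 | alternative 3 | dihydropyranyl diazoketone (C7 configuration left open) | CC(=[N+]=[N-])C(=O)C[C@@H]1OC(C(=C)O[Si](C)(C)C(C)(C)C)[C@@H](O[Si](C)(C)C(C)(C)C)C=C1C
A6 | alternative 3 | oxa-bridged bicyclic ketone with the C7–C8 silyl enol ether | C[C@]12C/C(O[Si](C)(C)C(C)(C)C)=C\[C@@H](O[Si](C)(C)C(C)(C)C)/C=C(C)\[C@H](CC1=O)O2
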